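Ring C is disconnected at O1–C2 and C3–C4, back to a protected phloroglucinaldehyde and a two-carbon styryl sulfonium salt. In the key step the phenolic oxygen O1 adds to the benzylic carbon C2 of the alkenylsulfonium, the sulfur ylide so formed at C3 attacks the aldehyde carbon C4, and the aldehyde oxygen displaces diphenyl sulfide to become the C3 oxygen (a 3,4-epoxyflavan). The step exploits the ortho relationship of O1 and C4 on ring A and the α-oxygenated ketone C3–O/C4=O of ring C. Kornblum-type opening of the oxirane with DMSO gives the 3-hydroxy-4-ketone; acylative kinetic resolution installs the hexanoate and the absolute configuration; hydrogenolysis frees the phenols.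

Key step: step 3

Assumption: compounds 5 to 8 are racemic and are drawn as the enantiomer that goes on to the target; HBTM is written for the catalyst enantiomer that acylates the (2R,3R)-alcohol.

Step 1
Reactants: 1 2,4,6-trihydroxybenzaldehyde
Product: 2 2,4-bis(benzyloxy)-6-hydroxybenzaldehyde
Conditions: BnBr (2.05 equiv), K2CO3 (2.1 equiv), DMF, 0 °C to rt
Reagents that add atoms: benzyl bromide BrCc1ccccc1
Why: Williamson etherification takes the para hydroxyl and one ortho hydroxyl, and the remaining ortho hydroxyl, held in a hydrogen bond to the formyl group, should stay free as the future O1.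

Step 2
Reactants: 3 styrene
Product: 4 (E)-diphenyl(2-phenylethenyl)sulfonium trifluoromethanesulfonate
Conditions: Ph2SO, Tf2O, CH2Cl2, −78 °C; then 3, −78 to 0 °C; precipitation with Et2O
Reagents that add atoms: diphenyl sulfoxide O=S(c1ccccc1)c1ccccc1; trifluoromethanesulfonic anhydride O=S(=O)(OS(=O)(=O)C(F)(F)F)C(F)(F)F
Why: Interrupted Pummerer-type activation: the Tf2O-activated sulfoxide is attacked by the terminal carbon of styrene, and loss of the proton next to sulfur from the benzylic cation should give the E-alkenylsulfonium salt.

Step 3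
Reactants: 2 2,4-bis(benzyloxy)-6-hydroxybenzaldehyde, 4 (E)-diphenyl(2-phenylethenyl)sulfonium trifluoromethanesulfonate
Product: 6 rac-(2R,3S,4S)-5,7-bis(benzyloxy)-3,4-epoxy-2-phenylchromane (oxirane anti to the 2-phenyl group), via sulfonium ylide 5 (not isolated)
Conditions: 4 (1.2 equiv), Cs2CO3 (2 equiv), CH2Cl2/MeCN, 0 °C to rt; filtration through basic alumina, crude 6 used at once
Reagents that add atoms: none
Why: The phenoxide of 2 adds to the β-carbon (C2) of the alkenylsulfonium 4 to give the sulfonium ylide 5 (O1–C2), whose carbanion C3 attacks the neighbouring aldehyde carbon C4 (C3–C4), and the alkoxide then expels diphenyl sulfide at C3, so that the aldehyde oxygen becomes the C3 oxygen of the target. This is a tandem oxa-Michael/Johnson–Corey–Chaykovsky epoxy-annulation, the reaction type known for vinylsulfonium salts with amino and hydroxy carbonyl compounds. Ring C is closed by a 6-exo-trig addition of the ylide to the carbonyl group and the oxirane by a 3-exo-tet displacement. C3 and C4 are set together by the anti-periplanar betaine (cis-fused oxirane), and C2 relative to C3 by a chair-like transition state with the 2-phenyl group pseudo-equatorial while the conjugate addition stays reversible, so the oxirane should form anti to phenyl (2,3-trans); the product is racemic and the absolute configuration is secured in step 5. The step needs O-attack of the phenoxide at the β-carbon of 4 and capture of the ylide before it is protonated, which the sulfonium group as sole activating group and the tethered ortho aldehyde should secure.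

Step 4
Reactants: 6 rac-(2R,3S,4S)-5,7-bis(benzyloxy)-3,4-epoxy-2-phenylchromane
Product: 8 rac-(2R,3R)-5,7-bis(benzyloxy)-3-hydroxy-2-phenylchroman-4-one, via alkoxysulfonium triflate 7 (not isolated)
Conditions: DMSO (10 equiv), TfOH (1.0 equiv), CH2Cl2, −60 to −20 °C; then i-Pr2NEt (3 equiv), −20 °C to rt
Reagents that add atoms: dimethyl sulfoxide CS(C)=O
Why: Kornblum-type oxidative opening: acid ionises the oxirane at the electron-rich benzylic C4, DMSO captures the cation as alkoxysulfonium salt 7, and base-induced collapse of its ylide should give the C4 ketone and dimethyl sulfide while C2 and the C3–O bond (2,3-trans) are untouched.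

Step 5
Reactants: 8 rac-(2R,3R)-5,7-bis(benzyloxy)-3-hydroxy-2-phenylchroman-4-one, 9 hexanoic anhydride
Product: 10 (2R,3R)-5,7-bis(benzyloxy)-4-oxo-2-phenylchroman-3-yl hexanoate
Conditions: 9 (0.5 equiv), HBTM [2-phenyl-3,4-dihydro-2H-pyrimido[2,1-b][1,3]benzothiazole] (5 mol%, whichever enantiomer leads to the 2R,3R ester), i-Pr2NEt (0.6 equiv), CHCl3, 0 °C, run to about half conversion; chromatography
Reagents that add atoms: none
Why: Acylative kinetic resolution by enantioselective acyl transfer from the N-acyl isothiouronium ion (known for trans-2-arylcycloalkanols and α-hydroxy carbonyl compounds) should esterify the (2R,3R)-alcohol and leave the (2S,3S)-alcohol to be removed, which fixes both stereocentres of the target in absolute terms.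

Step 6
Reactants: 10 (2R,3R)-5,7-bis(benzyloxy)-4-oxo-2-phenylchroman-3-yl hexanoate
Product: 11 (2R,3R)-5,7-dihydroxy-4-oxo-2-phenylchroman-3-yl hexanoate
Conditions: H2 (1 atm), 10% Pd/C, EtOAc, rt
Reagents that add atoms: none
Why: Catalytic hydrogenolysis of the two aryl benzyl ethers under neutral conditions should spare the hexanoate, the aryl ketone and the cyclic C2–O1 ether, so neither stereocentre is touched.

Compound list
1 | 2,4,6-trihydroxybenzaldehyde | O=Cc1c(O)cc(O)cc1O | starting material
2 | 2,4-bis(benzyloxy)-6-hydroxybenzaldehyde | O=Cc1c(O)cc(OCc2ccccc2)cc1OCc1ccccc1 | intermediate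
3 | styrene | C=Cc1ccccc1 | starting material
4 | (E)-diphenyl(2-phenylethenyl)sulfonium trifluoromethanesulfonate | [O-]S(=O)(=O)C(F)(F)F.c1ccccc1/C=C/[S+](c1ccccc1)c1ccccc1 | intermediate
5 | rac-diphenylsulfonium 2-[3,5-bis(benzyloxy)-2-formylphenoxy]-2-phenylethanide (sulfonium ylide, not isolated) | O=Cc1c(OCc2ccccc2)cc(OCc2ccccc2)cc1O[C@@H]([CH-][S+](c1ccccc1)c1ccccc1)c1ccccc1 | intermediate
6 | rac-(2R,3S,4S)-5,7-bis(benzyloxy)-3,4-epoxy-2-phenylchromane (2,3-trans, oxirane anti to phenyl) | O3[C@H]1[C@@H]3c2c(OCc4ccccc4)cc(OCc4ccccc4)cc2O[C@@H]1c1ccccc1 | intermediate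
7 | rac-2,3-trans-5,7-bis(benzyloxy)-4-[(dimethylsulfonio)oxy]-3-hydroxy-2-phenylchromane trifluoromethanesulfonate (C4 epimers, not isolated) | O[C@H]1C(O[S+](C)C)c2c(OCc3ccccc3)cc(OCc3ccccc3)cc2O[C@@H]1c1ccccc1.[O-]S(=O)(=O)C(F)(F)F | intermediate
8 | rac-(2R,3R)-5,7-bis(benzyloxy)-3-hydroxy-2-phenylchroman-4-one | O[C@H]1C(=O)c2c(OCc3ccccc3)cc(OCc3ccccc3)cc2O[C@@H]1c1ccccc1 | intermediate
9 | hexanoic anhydride | CCCCCC(=O)OC(=O)CCCCC | starting material
10 | (2R,3R)-5,7-bis(benzyloxy)-4-oxo-2-phenylchroman-3-yl hexanoate | CCCCCC(=O)O[C@H]1C(=O)c2c(OCc3ccccc3)cc(OCc3ccccc3)cc2O[C@@H]1c1ccccc1 | intermediate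
11 | (2R,3R)-5,7-dihydroxy-4-oxo-2-phenylchroman-3-yl hexanoate | CCCCCC(=O)O[C@H]1C(=O)c2c(O)cc(O)cc2O[C@@H]1c1ccccc1 | target

Total step count: 6. Longest linear sequence: 5 steps (steps 1, 3, 4, 5 and 6 from 1; step 2 is a one-step branch).

Steps most likely to fail

1. Step 3 (key step). The hydrogen-bonded phenoxide may add too slowly to the β-phenyl-substituted alkenylsulfonium, so that base-induced elimination of 4 or protonation and decay of the ylide win, or the anti selectivity of ring closure may erode. A 2,3-cis oxirane would not be lost, since after step 4 its ketol can be epimerised at C3 (catalytic DBU) to the diequatorial trans ketol 8. Fallback, setting out from 2: heating with (E)-styrylboronic acid and catalytic dibenzylamine (dioxane, 90 °C; Petasis borono-Mannich addition, loss of the amine and oxa-6π electrocyclisation) should give rac-5,7-bis(benzyloxy)-2-phenyl-2H-chromene F1. Epoxidation with dimethyldioxirane (acetone, −20 °C) anti to the 2-phenyl group then returns to the route at 6.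

2. Step 4. The C4 cation may undergo a 1,2-hydride shift from C3 (semipinacol rearrangement to the 3-ketone) or lose a proton faster than DMSO captures it. Fallback, setting out from 6: buffered hydrolytic opening (THF/H2O, NaHCO3, rt) should give rac-2,3-trans-5,7-bis(benzyloxy)-2-phenylchromane-3,4-diol F2 as a C4 epimer mixture. DDQ (dioxane, rt) then dehydrogenates only the electron-rich benzylic C4 carbinol and returns to the route at 8.

3. Step 5. The acyl-transfer catalyst may discriminate the enantiomers of this hindered, hydrogen-bonded ketol too weakly, which would erode the enantiomeric purity of the ester. Fallback, setting out from racemic 8: asymmetric transfer hydrogenation under kinetic resolution (RuCl(TsDPEN)(p-cymene), HCO2H/Et3N, EtOAc, rt; the catalyst enantiomer that reduces the (2S,3S) ketone) should convert the unwanted enantiomer into (2S,3R)-5,7-bis(benzyloxy)-2-phenylchromane-3,4-diol F3 and leave the (2R,3R) enantiomer of 8. This is separated and esterified without any selectivity requirement (9, DMAP, pyridine, CH2Cl2, 0 °C), coming back to the route at 10.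

Further compounds
F1 | step 3 | rac-5,7-bis(benzyloxy)-2-phenyl-2H-chromene | C1=Cc2c(OCc3ccccc3)cc(OCc3ccccc3)cc2O[C@@H]1c1ccccc1
F2 | step 4 | rac-2,3-trans-5,7-bis(benzyloxy)-2-phenylchromane-3,4-diol (C4 epimers) | O[C@H]1C(O)c2c(OCc3ccccc3)cc(OCc3ccccc3)cc2O[C@@H]1c1ccccc1
F3 | step 5 | (2S,3R)-5,7-bis(benzyloxy)-2-phenylchromane-3,4-diol (2,3-trans, C4 not assigned) | O[C@@H]1C(O)c2c(OCc3ccccc3)cc(OCc3ccccc3)cc2O[C@H]1c1ccccc1
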